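**Remark on the chemistry (assumptions):** Chamigrene numbering is used for all intermediates (ring B = C1–C6, ring A = C6–C11, C6 = spiro carbon, C14 = exocyclic methylene carbon). Lactone 7 is taken as commercially available. Each bromochlorination is run with the ligand enantiomer that gives the configuration drawn.

## Analysis of the target

The target (19) is a spiro[5.5]undecane (chamigrane). Ring A (C6–C11) carries the exocyclic C7=C14 methylene, the C11 gem-dimethyl group and a secondary, neopentyl bromide at C10; ring B (C1–C6) carries a secondary bromide at C2 next to a tertiary chloride and a methyl group at C3. The four stereocenters C2, C3, C6 and C10 are all S; C6 is stereogenic only because ring B is unsymmetrical, so it has to be related to C10 across ring A and to C2/C3 across ring B. C2–Br and C3–Cl are trans, the bromine is cis to C11 and the chlorine cis to C7, and on ring A the C1 methylene is trans to the C10 bromine. Because C11 is quaternary, ring B should have one accessible chair only (C11 equatorial, C7 axial), and in it the C2 bromine and the C3 chlorine are both equatorial while the C3 methyl is axial. This trans-diequatorial halogen pair decides the strategy: anti addition of bromine and chloride to a C2=C3 olefin of a preformed spirocycle must pass through trans-diaxial opening (Fürst–Plattner rule) and is expected to give the other, diaxial trans diastereomer. On ring A, with the C10 bromine equatorial, C1 is axial and C5 equatorial, so C1–C6 is the bond that axial alkylation of a ring A enolate would form. Further difficulties are the vicinal quaternary pair C6/C11, the C10 bromide that cannot be made by substitution, and the lability of the β-bromo tertiary chloride and of the exocyclic olefin.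

## Retrosynthetic reasoning

**C7=C14.** 19 is traced back to the spiro ketone 18. The carbonyl at C7 is the handle that makes C6 nucleophilic in both ring closures, and it is exchanged for the methylene only at the end, under conditions without base or Lewis acid.

**C1–C6 (key disconnection).** Ring B of 18 is opened at C1–C6. This leads to the monocyclic ring A enone 16, whose open arm C5–C1 already carries the C2 bromide and the C3 chloride and ends in a C1 tosylate. The cut is made here because the two ring B halogens can then be set on an open chain, where anti addition has no conformational bias to fight. It is made at C1–C6 and not at C5–C6 because the last bond to C6 is formed axially on ring A, and in 19 the axial ring A substituent of C6 is C1. Forward, conjugate reduction of 16 must unmask the C6 enolate regiospecifically (as 17), and this enolate must close ring B at C1. In that one operation the spiro quaternary center is created next to C11, and C6 is related to C10 by ring A and to C2/C3 by the chair of ring B.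

**C5=C6 unsaturation.** 16 is traced back to the allyl β-keto ester 15 by a decarboxylation–dehydrogenation. The ester at C6 therefore serves twice: it defines where ring A closes (next paragraph), and on leaving it stores the position of the later enolate in the C5=C6 double bond.

**C6–C11.** Ring A of 15 is opened at C6–C11, which leads to the open-chain β-keto ester 13 and its silyl enol ether 14. This is the only disconnection that gives the C10 bromide and the quaternary C11 together: forward, a bromonium ion on C10/C11 is opened at C11 by the enol carbon C6. The configuration at C10 comes from an enantioenriched bromochloride, and C6 need not be controlled here because it is erased on the way to 16.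

**C5–C6.** 13 is cut into the β-keto ester 6 and the bromo tosylate 11 (alkylation of a stabilised enolate). Of the three electrophilic sites of 11 only C5–Br is unhindered, so the C1 tosylate is carried through dormant.

**C8–C9 and the right-hand halogens.** 6 is cut into allyl acetoacetate 4 and the triflate 3. 3 comes from the bromochloro alcohol 2, and 2 from prenol 1 by an enantioselective bromochlorination that sets C10.

**Left-hand halogens.** 11 comes from the bromochloro alcohol 10, and 10 from the Z allylic alcohol 9 by the same kind of bromochlorination. The olefin must be Z so that anti addition gives the pair that is trans on ring B. 9 comes from the ester 8, and 8 from the lactone 7, whose ring supplies the Z geometry and whose opening differentiates C5 from C1.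

## Alternatives that were turned down

**Alternative 1:** The textbook route cuts ring B at C1–C6 and C4–C5. The forward key step is a Diels–Alder reaction of the exocyclic enone A1 with a methyl-substituted C5 diene to give the spiro enone A2. Methylenation would give the bromo diene A3, and bromochlorination of its C2=C3 olefin would finish the synthesis. It was turned down on the last step. In A3 ring B is locked with C11 equatorial. The only opening that is both Markovnikov and trans-diaxial places bromine axial at C2, syn to C7, and chlorine axial at C3. This is the C2,C3-bis-epimer A4 and not 19. The bromonium ion on the other face would have to be opened diequatorially, or at C2 with the wrong regiochemistry. In addition, the exocyclic olefin of A3 competes for the electrophile, and the facial selectivity of the cycloaddition rests on the remote C10 bromine. The route is short, but it is expected to end in the wrong diastereomer.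

**Alternative 2:** The biomimetic route cuts C6–C11 with ring B in place. The forward key step is a bromonium ion on C10/C11 of the bromochloro bisabolene A5, opened by the exocyclic tetrasubstituted C6=C7 olefin, followed by proton loss to 19. It was turned down because the outcome at C6 is stereospecific in the olefin geometry. A chair with the C10 bromine equatorial makes the arm cis to C8 axial, so only the Z isomer A5 gives 19 and the E isomer A6 gives the C6 epimer. The two arms of ring B differ only at remote carbons, so no olefination can be expected to select between A5 and A6. Proton loss from the C7 cation would also give endocyclic and exocyclic olefins. Finally, the ring B halogens would have to be installed next to two more nucleophilic olefins.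

**Alternative 3:** A vinylogous variant cuts the same C6–C11 bond, but from the silyl dienol ether A7, in which C6 is the γ-carbon of a ring B dienol ether. The forward key step is solvolysis of the C11 chloride and attack of C6 on the bromonium ion to give the spiro enone A8, without any olefin geometry to control. It was turned down because the C2 bromide and the C3 chloride would then have to be introduced on the locked spirocycle A8, which meets the same trans-diaxial problem as Alternative 1. The configuration at C6 would also rest only on the small difference between an sp2 and an sp3 arm in the chair, and C7 would need a ketal that costs three further steps.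

Key step: step 11

## Route

Step 1
Reactants: 1 prenol (3-methylbut-2-en-1-ol)
Product: 2 (S)-2-bromo-3-chloro-3-methylbutan-1-ol
Conditions: N-bromosuccinimide (1.05 equiv), ClTi(OiPr)3 (1.1 equiv), chiral tridentate Schiff-base diol ligand (20 mol %), hexanes, −20 °C
Reagents that add atoms: N-bromosuccinimide O=C1CCC(=O)N1Br; chlorotitanium triisopropoxide CC(C)O[Ti](Cl)(OC(C)C)OC(C)C
Why: Catalytic enantioselective bromochlorination of an allylic alcohol: the titanium-bound alkoxide is brominated on the face set by the ligand, and chloride is delivered from titanium to the distal tertiary carbon (Markovnikov, anti addition). This sets the later C10 stereocenter.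

Step 2
Reactants: 2 (S)-2-bromo-3-chloro-3-methylbutan-1-ol
Product: 3 (S)-2-bromo-3-chloro-3-methylbutyl trifluoromethanesulfonate
Conditions: Tf2O, 2,6-lutidine, CH2Cl2, −78 °C
Reagents that add atoms: trifluoromethanesulfonic anhydride O=S(=O)(OS(=O)(=O)C(F)(F)F)C(F)(F)F
Why: O-Sulfonylation of a primary alcohol; the β-bromine retards ionisation, so the triflate should persist at low temperature and be reactive enough for C-alkylation in step 3.

Step 3
Reactants: 4 allyl acetoacetate; 3 (S)-2-bromo-3-chloro-3-methylbutyl trifluoromethanesulfonate
Product: 6 allyl (S)-6-bromo-7-chloro-7-methyl-3-oxooctanoate, via dilithium dianion of allyl acetoacetate 5 (not isolated)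
Conditions: LiN(iPr)2 (2.1 equiv), THF, −78 to 0 °C; then 3, −78 °C
Reagents that add atoms: none
Why: γ-Alkylation of a β-keto ester dianion, whose terminal carbanion is the more reactive site, forms C8–C9. Substitution at the primary triflate should outrun elimination at −78 °C, and the C10 stereocenter is not involved.

Step 4
Reactants: 7 4-methyl-5,6-dihydro-2H-pyran-2-one
Product: 8 methyl (Z)-5-bromo-3-methylpent-2-enoate
Conditions: HBr (gas, excess), MeOH, 0 to 23 °C
Reagents that add atoms: hydrogen bromide Br; methanol CO
Why: Conversion of a lactone into an ω-bromo ester: bromide attacks the O-alkyl carbon (C5) of the protonated lactone and the acid is esterified (Fischer esterification). The Z geometry is inherited from the ring, and C5 is differentiated from C1 in the same operation.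

Step 5
Reactants: 8 methyl (Z)-5-bromo-3-methylpent-2-enoate
Product: 9 (Z)-5-bromo-3-methylpent-2-en-1-ol
Conditions: iBu2AlH (2.5 equiv), CH2Cl2, −78 °C
Reagents that add atoms: none
Why: 1,2-Reduction of an α,β-unsaturated ester to the allylic alcohol; at low temperature the primary bromide and the Z olefin should stay untouched.

Step 6
Reactants: 9 (Z)-5-bromo-3-methylpent-2-en-1-ol
Product: 10 (2S,3S)-2,5-dibromo-3-chloro-3-methylpentan-1-ol
Conditions: N-bromosuccinimide (1.05 equiv), ClTi(OiPr)3 (1.1 equiv), chiral tridentate Schiff-base diol ligand (20 mol %), hexanes–CH2Cl2, −20 °C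
Reagents that add atoms: N-bromosuccinimide O=C1CCC(=O)N1Br; chlorotitanium triisopropoxide CC(C)O[Ti](Cl)(OC(C)C)OC(C)C
Why: The same ligand-controlled bromochlorination as in step 1: anti addition across the Z olefin, bromine to C2 and chloride from titanium to the tertiary C3, gives the (2S,3S) pair that becomes trans on ring B. The absolute sense is chosen with the ligand enantiomer, independently of C10.

Step 7
Reactants: 10 (2S,3S)-2,5-dibromo-3-chloro-3-methylpentan-1-ol
Product: 11 (2S,3S)-2,5-dibromo-3-chloro-3-methylpentyl 4-methylbenzenesulfonate
Conditions: TsCl, pyridine, CH2Cl2, 0 °C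
Reagents that add atoms: 4-methylbenzenesulfonyl chloride Cc1ccc(cc1)S(=O)(=O)Cl
Why: Tosylation of a primary alcohol under mild base. The β-bromo, β-branched C1 tosylate is a poor electrophile toward external nucleophiles, so it should stay dormant until step 11 while C5–Br remains the reactive end.

Step 8
Reactants: 6 allyl (S)-6-bromo-7-chloro-7-methyl-3-oxooctanoate; 11 (2S,3S)-2,5-dibromo-3-chloro-3-methylpentyl 4-methylbenzenesulfonate
Product: 13 allyl (6S)-6-bromo-2-[(3S,4S)-4-bromo-3-chloro-3-methyl-5-(tosyloxy)pentyl]-7-chloro-7-methyl-3-oxooctanoate (epimeric at C2), via sodium enolate of the β-keto ester 12 (not isolated)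
Conditions: NaH (1.0 equiv), THF–DMF, 0 °C; then 11, 40 °C
Reagents that add atoms: none
Why: Acetoacetic ester alkylation forms C5–C6. The unhindered primary C5–Br should react well before the hindered C1 tosylate or the neopentyl-type C2 bromide, and one equivalent of base limits a second, ring-forming alkylation. The new center at C6 is an inconsequential mixture.

Step 9
Reactants: 13 allyl (6S)-6-bromo-2-[(3S,4S)-4-bromo-3-chloro-3-methyl-5-(tosyloxy)pentyl]-7-chloro-7-methyl-3-oxooctanoate
Product: 15 allyl (5S)-5-bromo-1-[(3S,4S)-4-bromo-3-chloro-3-methyl-5-(tosyloxy)pentyl]-6,6-dimethyl-2-oxocyclohexane-1-carboxylate (epimeric at C1), via trimethylsilyl enol ether 14 (not isolated)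
Conditions: Me3SiCl, Et3N, MeCN, 23 °C; filter, concentrate; then (CF3)2CHOH, 2,6-di-tert-butylpyridine (20 mol %), 23 °C
Reagents that add atoms: none
Why: Cation–olefin (bromonium) cyclization started by solvolysis of a vicinal bromochloride: in the ionising, non-nucleophilic fluoro alcohol the tertiary C11–Cl leaves with anchimeric help from the anti C10–Br, and the enantioenriched bromonium ion is opened at C11 (Markovnikov, six-membered ring, chair with bromine equatorial) by the enol ether carbon C6, so C10 is carried over unchanged. The ester fixes the enol ether between C6 and C7, O-silylation blocks O-cyclization, and the C3–Cl, whose bromine is deactivated by the tosyloxymethyl group and which has no carbon nucleophile within reach, should ionise only reversibly. The C6 center forms as a mixture that is erased in step 10.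

Step 10
Reactants: 15 allyl (5S)-5-bromo-1-[(3S,4S)-4-bromo-3-chloro-3-methyl-5-(tosyloxy)pentyl]-6,6-dimethyl-2-oxocyclohexane-1-carboxylate
Product: 16 (4S)-4-bromo-2-[(3S,4S)-4-bromo-3-chloro-3-methyl-5-(tosyloxy)pentylidene]-3,3-dimethylcyclohexan-1-one (E/Z mixture)
Conditions: Pd(OAc)2 (10 mol %), PPh3 (10 mol %), MeCN, 80 °C
Reagents that add atoms: none
Why: Palladium-catalysed decarboxylation–dehydrogenation of an allyl β-keto carboxylate: zerovalent palladium formed in situ adds to the allyl ester, loss of CO2 gives a palladium enolate at C6, and β-hydride elimination gives the enone and propene. Elimination is possible only toward C5 because C11 is quaternary, so the enone is exocyclic; C6 loses its stereocenter and the place of the later enolate is stored in the C5=C6 bond.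

Step 11
Reactants: 16 (4S)-4-bromo-2-[(3S,4S)-4-bromo-3-chloro-3-methyl-5-(tosyloxy)pentylidene]-3,3-dimethylcyclohexan-1-one
Product: 18 (2S,3S,6R,10S)-2,10-dibromo-3-chloro-3,11,11-trimethylspiro[5.5]undecan-7-one, via triethylsilyl enol ether 17 (not isolated)
Conditions: RhCl(PPh3)3 (2 mol %), Et3SiH (1.2 equiv), toluene, 50 °C; then THF (0.01 M), Bu4N[Ph3SiF2] (1.1 equiv), 0 to 23 °C
Reagents that add atoms: none
Why: Mechanism: rhodium-catalysed 1,4-hydrosilylation of the s-cis exocyclic enone delivers hydride to C5 and silicon to oxygen, so the enol ether 17 forms only between C6 and C7; fluoride then frees the ammonium enolate, which displaces the primary C1 tosylate by SN2. The closest known reaction types are the conjugate hydrosilylation of enones, the fluoride-mediated regiospecific alkylation of silyl enol ethers, and the spiroannulation of cyclohexanone enolates with tethered sulfonates. Ring B closes in the 6-exo-tet mode through a chair; O-alkylation or alkylation from C8 would need an eight-membered ring, and attack at C2 would give a five-membered ring at a neopentyl-type secondary carbon. The new stereocenter C6 is controlled by C10: in the ring A half-chair with the C10 bromine pseudo-equatorial one C11 methyl is pseudo-axial, and C1 adds axially to C6 from the opposite face, syn to the axial C10–H and trans to bromine, whereas the other half-chair would force C1 in syn-axial to an axial bromine. The forming ring B chair places C11 equatorial and the planar C7 axial, and with the (2S,3S) arm this puts C2–Br and C3–Cl equatorial and only the C3 methyl axial, so both rings favour the same diastereomer (matched case). The selectivities needed are 1,4- over 1,2-hydrosilylation (s-cis enone, monohydrosilane) and alkylation over elimination in the C1–C3 array or γ-displacement of the C10 bromide (intramolecular six-membered path, no excess base, equatorial neopentyl C10–Br). C2, C3 and C10 are not α to the carbonyl and cannot epimerise.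

Step 12
Reactants: 18 (2S,3S,6R,10S)-2,10-dibromo-3-chloro-3,11,11-trimethylspiro[5.5]undecan-7-one
Product: 19 (2S,3S,6S,10S)-2,10-dibromo-3-chloro-3,11,11-trimethyl-7-methylidenespiro[5.5]undecane
Conditions: Cp2TiMe2 (3 equiv), toluene–THF, 65 °C, dark
Reagents that add atoms: dimethyltitanocene [CH3-].[CH3-].[Ti+4].C1=C[CH-]C=C1.C1=C[CH-]C=C1
Why: Petasis methylenation: the titanium methylidene formed thermally methylenates hindered and enolisable ketones without base or Lewis acid, which the two secondary bromides and the tertiary chloride should tolerate. No stereocenter is touched; the descriptor at C6 changes from R to S only because the priorities change.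

## Compound list

1 | prenol (3-methylbut-2-en-1-ol) | CC(C)=CCO | starting material
2 | (S)-2-bromo-3-chloro-3-methylbutan-1-ol | OC[C@H](Br)C(C)(C)Cl | intermediate
3 | (S)-2-bromo-3-chloro-3-methylbutyl trifluoromethanesulfonate | O=S(=O)(OC[C@H](Br)C(C)(C)Cl)C(F)(F)F | intermediate
4 | allyl acetoacetate | C=CCOC(=O)CC(C)=O | starting material
5 | dilithium dianion of allyl acetoacetate | [Li+].[Li+].C=CCOC(=O)[CH-]C(=O)[CH2-] | intermediate
6 | allyl (S)-6-bromo-7-chloro-7-methyl-3-oxooctanoate | C=CCOC(=O)CC(=O)CC[C@H](Br)C(C)(C)Cl | intermediate
7 | 4-methyl-5,6-dihydro-2H-pyran-2-one | CC1=CC(=O)OCC1 | starting material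
8 | methyl (Z)-5-bromo-3-methylpent-2-enoate | COC(=O)/C=C(/C)CCBr | intermediate
9 | (Z)-5-bromo-3-methylpent-2-en-1-ol | OC/C=C(/C)CCBr | intermediate
10 | (2S,3S)-2,5-dibromo-3-chloro-3-methylpentan-1-ol | BrCC[C@](C)(Cl)[C@@H](Br)CO | intermediate
11 | (2S,3S)-2,5-dibromo-3-chloro-3-methylpentyl 4-methylbenzenesulfonate | BrCC[C@](C)(Cl)[C@@H](Br)COS(=O)(=O)c1ccc(C)cc1 | intermediate
12 | sodium enolate of allyl (S)-6-bromo-7-chloro-7-methyl-3-oxooctanoate | [Na+].C=CCOC(=O)C=C([O-])CC[C@H](Br)C(C)(C)Cl | intermediate
13 | allyl (6S)-6-bromo-2-[(3S,4S)-4-bromo-3-chloro-3-methyl-5-(tosyloxy)pentyl]-7-chloro-7-methyl-3-oxooctanoate (epimeric at C2) | C=CCOC(=O)C(CC[C@](C)(Cl)[C@@H](Br)COS(=O)(=O)c1ccc(C)cc1)C(=O)CC[C@H](Br)C(C)(C)Cl | intermediate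
14 | allyl (6S)-6-bromo-2-[(3S,4S)-4-bromo-3-chloro-3-methyl-5-(tosyloxy)pentyl]-7-chloro-7-methyl-3-(trimethylsilyloxy)oct-2-enoate (E/Z mixture) | C=CCOC(=O)C(CC[C@](C)(Cl)[C@@H](Br)COS(=O)(=O)c1ccc(C)cc1)=C(O[Si](C)(C)C)CC[C@H](Br)C(C)(C)Cl | intermediate
15 | allyl (5S)-5-bromo-1-[(3S,4S)-4-bromo-3-chloro-3-methyl-5-(tosyloxy)pentyl]-6,6-dimethyl-2-oxocyclohexane-1-carboxylate (epimeric at C1) | C=CCOC(=O)C1(CC[C@](C)(Cl)[C@@H](Br)COS(=O)(=O)c2ccc(C)cc2)C(=O)CC[C@H](Br)C1(C)C | intermediate
16 | (4S)-4-bromo-2-[(3S,4S)-4-bromo-3-chloro-3-methyl-5-(tosyloxy)pentylidene]-3,3-dimethylcyclohexan-1-one (E/Z mixture) | O=C1CC[C@H](Br)C(C)(C)C1=CC[C@](C)(Cl)[C@@H](Br)COS(=O)(=O)c1ccc(C)cc1 | intermediate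
17 | [(4S)-4-bromo-2-[(3S,4S)-4-bromo-3-chloro-3-methyl-5-(tosyloxy)pentyl]-3,3-dimethylcyclohex-1-en-1-yl]oxy(triethyl)silane | CC[Si](CC)(CC)OC1=C(CC[C@](C)(Cl)[C@@H](Br)COS(=O)(=O)c2ccc(C)cc2)C(C)(C)[C@@H](Br)CC1 | intermediate
18 | (2S,3S,6R,10S)-2,10-dibromo-3-chloro-3,11,11-trimethylspiro[5.5]undecan-7-one | O=C1CC[C@H](Br)C(C)(C)[C@]12CC[C@](C)(Cl)[C@@H](Br)C2 | intermediate
19 | (2S,3S,6S,10S)-2,10-dibromo-3-chloro-3,11,11-trimethyl-7-methylidenespiro[5.5]undecane | C=C1CC[C@H](Br)C(C)(C)[C@]12CC[C@](C)(Cl)[C@@H](Br)C2 | target

## Step count and least certain steps

Total step count: 12. Longest linear sequence: 9 steps (7 to 19 through steps 4–12); the branch from prenol 1 (steps 1–3) joins in step 8.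

**Step 11 (key step).** The most likely failure is that the fluoride-liberated C6 enolate, hindered by C11, acts as a base before it closes the ring. This would show as loss of hydrogen bromide or of toluenesulfonic acid within the C1–C3 array, or as proton transfer that ends in the uncyclised saturated ketone. Part of the hydrosilylation may also take the 1,2 course. The fallback changes how the enolate is made. It sets out from 15: palladium-catalysed decarboxylative hydrogenolysis (Pd(OAc)2, PPh3, HCO2H, Et3N, THF, 23 °C) gives the saturated ketone (4S)-4-bromo-2-[(3S,4S)-4-bromo-3-chloro-3-methyl-5-(tosyloxy)pentyl]-3,3-dimethylcyclohexan-1-one F1. Treatment with KOtBu (1.0 equiv) in t-BuOH–THF at 0 °C then lets the two enolates interconvert. Only the C6 enolate can reach C1 through a six-membered transition state, since the C8 enolate would need an eight-membered ring, so the same axial spiroalkylation brings the route back at 18.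

**Step 9.** A fully substituted enol ether carbon has to bond to a tertiary carbon, which creates the vicinal quaternary pair C6/C11. Proton loss from the bromonium ion (an isopropenyl allylic bromide), O-cyclization after early desilylation, and capture of a C3 cation by the new ketone on long exposure are the processes most likely to compete. The fallback inverts the order of the two bond formations. It sets out from 6: the unsubstituted β-keto ester is cyclised through its enol in (CF3)2CHOH to allyl (5S)-5-bromo-6,6-dimethyl-2-oxocyclohexane-1-carboxylate F2. The quaternary center is then made by alkylation of F2 with 11 (Cs2CO3, DMF, 40 °C), which returns to the route at 15.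

**Step 3.** The strongly basic dianion may cause elimination in the β-bromo triflate (a vinyl bromide, or loss of both halogens) instead of substitution. The fallback uses a softer γ-nucleophile. It sets out from 3: alkylation of the lithium dienolate of 2,2,6-trimethyl-4H-1,3-dioxin-4-one (LiN(iPr)2, THF, −78 °C) gives 6-[(3S)-3-bromo-4-chloro-4-methylpentyl]-2,2-dimethyl-4H-1,3-dioxin-4-one F3. Thermolysis of F3 in toluene with allyl alcohol (acylketene capture, 100 °C) returns to the route at 6.

**Step 12.** The ketone is flanked by the spiro quaternary carbon, so methylenation may be slow, and long heating may cost hydrogen chloride from the tertiary chloride. The fallback replaces carbonyl olefination by addition and elimination. It sets out from 18: addition of Me3SiCH2MgCl with CeCl3 (THF, −78 °C) gives the β-hydroxysilane (2S,3S,6R,10S)-2,10-dibromo-3-chloro-3,11,11-trimethyl-7-[(trimethylsilyl)methyl]spiro[5.5]undecan-7-ol F4 (C7 epimers). Acid-mediated Peterson elimination of F4 (aqueous HF, MeCN, 0 °C) can only give the exocyclic olefin and returns to the route at 19.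

## Further compounds

F1 | step 11 | (4S)-4-bromo-2-[(3S,4S)-4-bromo-3-chloro-3-methyl-5-(tosyloxy)pentyl]-3,3-dimethylcyclohexan-1-one (C2 epimers) | O=C1CC[C@H](Br)C(C)(C)C1CC[C@](C)(Cl)[C@@H](Br)COS(=O)(=O)c1ccc(C)cc1
F2 | step 9 | allyl (5S)-5-bromo-6,6-dimethyl-2-oxocyclohexane-1-carboxylate | C=CCOC(=O)C1C(=O)CC[C@H](Br)C1(C)C
F3 | step 3 | 6-[(3S)-3-bromo-4-chloro-4-methylpentyl]-2,2-dimethyl-4H-1,3-dioxin-4-one | CC1(C)OC(=O)C=C(CC[C@H](Br)C(C)(C)Cl)O1
F4 | step 12 | (2S,3S,6R,10S)-2,10-dibromo-3-chloro-3,11,11-trimethyl-7-[(trimethylsilyl)methyl]spiro[5.5]undecan-7-ol (C7 epimers) | C[Si](C)(C)CC1(O)CC[C@H](Br)C(C)(C)[C@]12CC[C@](C)(Cl)[C@@H](Br)C2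
A1 | alternative 1 | (S)-4-bromo-3,3-dimethyl-2-methylidenecyclohexan-1-one | C=C1C(=O)CC[C@H](Br)C1(C)C
A2 | alternative 1 | (6R,10S)-10-bromo-3,11,11-trimethylspiro[5.5]undec-2-en-7-one | O=C1CC[C@H](Br)C(C)(C)[C@]12CCC(C)=CC2
A3 | alternative 1 | (6S,10S)-10-bromo-3,11,11-trimethyl-7-methylidenespiro[5.5]undec-2-ene | C=C1CC[C@H](Br)C(C)(C)[C@]12CCC(C)=CC2
A4 | alternative 1 | (2R,3R,6S,10S)-2,10-dibromo-3-chloro-3,11,11-trimethyl-7-methylidenespiro[5.5]undecane | C=C1CC[C@H](Br)C(C)(C)[C@]12CC[C@@](C)(Cl)[C@H](Br)C2
A5 | alternative 2 | (1S,2S)-2-bromo-1-chloro-1-methyl-4-[(Z)-6-methylhept-5-en-2-ylidene]cyclohexane | CC(C)=CCC/C(C)=C1\C[C@H](Br)[C@@](C)(Cl)CC1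
A6 | alternative 2 | (1S,2S)-2-bromo-1-chloro-1-methyl-4-[(E)-6-methylhept-5-en-2-ylidene]cyclohexane | CC(C)=CCC/C(C)=C1/C[C@H](Br)[C@@](C)(Cl)CC1
A7 | alternative 3 | [4-[2-[(3S)-3-bromo-4-chloro-4-methylpentyl]-1,3-dioxolan-2-yl]cyclohexa-1,3-dien-1-yl]oxy(trimethyl)silane | C[Si](C)(C)OC1=CC=C(CC1)C1(CC[C@H](Br)C(C)(C)Cl)OCCO1
A8 | alternative 3 | spiro enone, (6R,10S)-10-bromo-11,11-dimethylspiro[5.5]undec-1-ene-3,7-dione 7-(ethylene ketal) | O=C1C=C[C@@]2(CC1)C1(OCCO1)CC[C@H](Br)C2(C)C
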